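## Structural features

The target is a chain of three 2,3-dihydrobenzofurans. C3 of ring A is bonded to C4 of ring B, C3 of ring B to C4 of ring C, C3 of ring C carries a 3,5-dihydroxyphenyl group and C4 of ring A an (E)-3,4-dihydroxystyryl group; every C2 carries a 4-hydroxyphenyl group and every C6 a hydroxyl. The six stereocentres form three vicinal C2/C3 pairs, all trans: ring A (2R,3R), ring B (2S,3S), ring C (2R,3R). The pairs are separated by arenes, so each must be controlled on its own, and the local sense alternates along the chain. Fragile parts are the ten phenols, the electron-rich stilbene, and the three O1–C2 bonds, which are benzylic to a 4-oxygenated arene and can open to quinone methides or benzylic cations. The real difficulty is steric: each C3 sits on a benzo carbon C3a that is flanked by C7a–O and a substituted C4, and is also bonded to the ortho position of the next arene. The key step exploits that C2 of rings B and C is both bonded to O1 and para-benzylic to a free phenol, so each O1–C2 bond can be made last from a para-quinone methide and the C7a phenol, with C3 as the only centre that must already be in place. The precursor and product of the key step agree with the target in connectivity and in configuration at every shared centre, so no correction is needed there; the one design change is that the ring A halogen is carried as chloride instead of bromide, because a bromide would compete in the palladium couplings that build the chain.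

## Logic of the disconnections

28 ⇒ 27. Eight O–CH3 bonds are cut and no skeletal bond. Methyl ethers are the permanent protection because every building block carries them from the start. The forward step must cleave eight ethers without ionizing the three O1–C2 bonds or adding acid to the stilbene.

27 ⇒ 25 + 26. The bond between C4 of ring A and the vinyl carbon is cut. This keeps the stilbene away from every hydrogenation and every DDQ oxidation. The forward step is a Heck reaction at a hindered, electron-rich aryl chloride beside two free phenols, and it must give the E alkene.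

25 ⇒ 23 (through 24). The O1–C2 bonds of rings B and C are cut. Two rings and two stereocentres disappear, and what remains is an open bis(triarylethane) whose stereocentres are the two C3 atoms and ring A. The forward step must oxidize only the two 4-hydroxybenzyl CH2 groups and close both rings trans.

23 ⇒ 22 ⇒ 21. Four O–Si bonds and one O–CH3 bond are cut. The silyl ethers keep the phenols of units B and C masked while ring A is closed, and the methyl cap on ring A removes the phenol that would let DDQ attack C2–H of ring A later. The forward steps need fluoride that frees four phenols without base damage, and a methylation that meets only one free phenol.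

21 ⇒ 19 (through 20) ⇒ 18. The O1–C2 bond of ring A is cut in the same way as in the key step, and before that two acetal C–O bonds. The gain is an all-acyclic tris(triarylethane). The forward steps need an acid that removes two MOM groups while four aryl silyl ethers stay, and a DDQ oxidation that finds only one free 4-hydroxybenzyl group.

18 ⇒ 17, 13 ⇒ 12, 10 ⇒ 9. In each case the C3–H and C2–H bonds are cut, which returns a triarylethylene. Each stereocentre is thereby traced to an alkene geometry and a catalyst antipode. Because all three alkenes have the same geometry while the local sense at C3 alternates, the three hydrogenations are run separately with the ligand antipodes (R), (S), (R). Each forward step must reduce a congested trisubstituted alkene under catalyst control.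

17 ⇒ 14 + 16, 12 ⇒ 11 + 7, 9 ⇒ 7 + 8, with 14 ⇒ 13 and 11 ⇒ 10. The bond from each alkene carbon C3 to C4 of the next arene (or to the 3,5-dimethoxyphenyl group) is cut, and the C–B bond is traced to C–Cl. The chain becomes two monomers and one boronic acid, and the chloride serves first as a latent boronate and finally as the ring A handle. The forward couplings must keep the alkene geometry, must not touch the aryl chlorides, and must tolerate an ortho-branched boronate.

7 ⇒ 6 and 16 ⇒ 15; 6 and 15 ⇒ 5. The enol C–OTf bond and the phenol protecting groups are cut. Both monomers come from one diphenol ketone and differ only in protection (silyl for units B and C, MOM for unit A). The enolization must give the Z enol triflate only.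

5 ⇒ 4 ⇒ 1 + 2. The C3a–C3 bond is cut. This most hindered aryl–carbon bond is made first, by acylation of the simplest arene. The forward step must acylate 2 next to chlorine and not between the methoxy groups, and the Lewis acid in the next step must unmask only the ortho oxygen.

## Other disconnections considered

Alternative 1: The cut is the C3–C3a bond of ring C, made by ring contraction of flavanone A2 to the trans ester triflate A1. In the forward step PhI(OAc)2 (trivalent iodine) with HC(OMe)3 and H2SO4 converts the enol ether of A2 into an iodane at C3, the benzo carbon shifts from C4 to C3, and the former carbonyl carbon leaves the ring as the methyl ester. In its favour, flavanones of high enantiomeric purity are accessible by established asymmetric conjugate additions, C2 passes through untouched, the migration gives the trans product, and the triflate is a usable handle. Against it here, it delivers ring C only; the ester stands where the 3,5-dimethoxyphenyl group must be, so a decarboxylative arylation through a C3 radical is needed; and joining the triflate of A1 to C3 of ring B brings back the hindered coupling. On structure, A1 takes its C2 centre from the flavanone and avoids one congested hydrogenation, which is better than the chosen plan for ring C. On mechanism, a stereospecific shift and a reversible oxa-addition are equal in trans control, and the alternative needs no oxidant near free phenols, which is also a point in its favour. On step economy it is worse: rings A and B need another method and the ester exchange costs extra steps, whereas step 19 closes two rings at once.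

Alternative 2: The cut is through the benzene ring of ring B, at C7a–C3a, C7–C6 and C5–C4. In the forward step Cp*RuCl(cod) (divalent ruthenium) joins the 1,6-diyne A4 with ethoxyacetylene A5 to give A3, closing the arene and with it the dihydrofuran. In its favour, the most congested arene is built around its substituents, so no cross-coupling is needed at a doubly ortho-substituted carbon; this is better than the chosen plan on steric access. The C2/C3 pair is fixed in the open chain and not touched, and the meta relation between the ethoxy group and the acetal is the normal regiochemical outcome for a diyne with one substituted terminus. Against it here, A4 needs the anti C2/C3 pair with ring C already attached, it carries a hydrolytically labile ynol ether, and the acetal of A3 still has to become C3 of ring A with its own stereocentre. On structure the two plans are equal in the oxygenation pattern reached. On mechanism the cycloaddition is equal or better, since it needs no oxidant. On step economy it is worse, because each ring needs its own diyne and nothing is done twofold.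

Alternative 3: The cut is at C2–C3 and O1–C2 of ring A. In the forward step base converts the phenol sulfone A7 into an ortho-quinone methide and the sulfonium salt A8 into its ylide; the ylide carbon adds to C3 and the phenoxide then displaces the sulfide, giving A6. In its favour, ring A is made last and convergently, the anti addition followed by backside displacement gives the trans ring, and no oxidant is used. A6 is fully methylated and so more robust than 25, and its bromide meets no palladium catalyst before the Heck step; on both points the alternative is better than the chosen plan. Against it here, rings B and C must already exist, so it does not solve them. C3 of ring A is created in the same step as C2, so its face is decided jointly by the sulfonium reagent and the large chiral substituent, with a real chance of a mismatched pair. The ortho-quinone methide is flanked by bromine and the ring B arene and is twisted, which slows the addition. On structure the chosen plan is simpler, because C3 is preset and only C2 is made. On mechanism the two are equal in trans control. On step economy the alternative is equal for ring A alone and worse overall.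

Key step: step 19

Remark 1: units A, B and C are the blocks that become rings A, B and C; C3 and C7a of a unit are the atoms that carry these numbers in the finished ring.
Remark 2: the sense of the iridium catalyst is assigned by the quadrant model for E trisubstituted aryl alkenes (analogy with (E)-1,2-diphenylpropene); the (R) ligand is assumed to give the centre needed in units A and C and the (S) ligand that in unit B, and the antipodes are exchanged in steps 6, 9 and 14 if step 6 shows the opposite sense.
Remark 3: compounds 1, 2, 8 and 26 are taken as catalogue chemicals.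
Remark 4: tBu-PHOX is 4-tert-butyl-2-[2-(diphenylphosphino)phenyl]-4,5-dihydrooxazole.

## Steps

Step 1
Reactants: 1 2-(4-isopropoxyphenyl)acetic acid; 2 1-chloro-3,5-dimethoxybenzene
Product: 4 1-(2-chloro-4,6-dimethoxyphenyl)-2-(4-isopropoxyphenyl)ethan-1-one, via acid chloride 3 (not isolated)
Conditions: (COCl)2, DMF (cat.), CH2Cl2, 0 °C → rt; then 2, AlCl3 (1.2 equiv), CH2Cl2, −20 → 0 °C
Reagents that add atoms: none
Why: Friedel–Crafts acylation; the acylium ion should attack the position of 2 that is ortho to chlorine and para to a methoxy group, not the site squeezed between two methoxy groups, as in formylation of the same arene. Any isopropyl ether lost to AlCl3 converges in step 2.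

Step 2
Reactants: 4 1-(2-chloro-4,6-dimethoxyphenyl)-2-(4-isopropoxyphenyl)ethan-1-one
Product: 5 1-(2-chloro-6-hydroxy-4-methoxyphenyl)-2-(4-hydroxyphenyl)ethan-1-one
Conditions: BCl3 (4 equiv), CH2Cl2, −78 → 0 °C; MeOH, then aq. NaHCO3
Reagents that add atoms: none
Why: Lewis acid ether cleavage; BCl3 chelated between the ketone and the ortho methoxy group cleaves that ether selectively and also removes the isopropyl group, while the unchelated methoxy group para to the ketone should stay.

Step 3
Reactants: 5 1-(2-chloro-6-hydroxy-4-methoxyphenyl)-2-(4-hydroxyphenyl)ethan-1-one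
Product: 6 1-[2-chloro-4-methoxy-6-(triisopropylsilyloxy)phenyl]-2-[4-(triisopropylsilyloxy)phenyl]ethan-1-one
Conditions: i-Pr3SiOTf (2.3 equiv), 2,6-lutidine, CH2Cl2, 0 °C → rt
Reagents that add atoms: triisopropylsilyl trifluoromethanesulfonate, CC(C)[Si](OS(=O)(=O)C(F)(F)F)(C(C)C)C(C)C
Why: O-silylation of both phenols; the aryl triisopropylsilyl ethers are expected to survive aqueous base, dilute acid, hydrogenation and DDQ and to fall to fluoride at the end.

Step 4
Reactants: 6 1-[2-chloro-4-methoxy-6-(triisopropylsilyloxy)phenyl]-2-[4-(triisopropylsilyloxy)phenyl]ethan-1-one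
Product: 7 (Z)-1-[2-chloro-4-methoxy-6-(triisopropylsilyloxy)phenyl]-2-[4-(triisopropylsilyloxy)phenyl]vinyl trifluoromethanesulfonate
Conditions: KN(SiMe3)2, THF, −78 °C; PhNTf2, −78 → −20 °C
Reagents that add atoms: N-phenylbis(trifluoromethanesulfonimide), O=S(=O)(N(c1ccccc1)S(=O)(=O)C(F)(F)F)C(F)(F)F
Why: enolate O-triflation; the enolate should place the 2,6-disubstituted aryl group trans to the 4-silyloxyphenyl group to avoid A(1,3) strain, which gives the Z enol triflate. Trapping at −78 °C limits silyl migration from the ortho silyl ether to the enolate oxygen.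

Step 5
Reactants: 7 (Z)-enol triflate of unit B/C; 8 (3,5-dimethoxyphenyl)boronic acid
Product: 9 (E)-1-[2-chloro-4-methoxy-6-(triisopropylsilyloxy)phenyl]-1-(3,5-dimethoxyphenyl)-2-[4-(triisopropylsilyloxy)phenyl]ethene
Conditions: Pd(PPh3)4 (5 mol%), Na2CO3 (aq.), DME, 70 °C
Reagents that add atoms: none
Why: Suzuki–Miyaura coupling of an enol triflate with retention of alkene geometry; zerovalent palladium with PPh3 inserts into C–OTf and should leave the aryl chloride alone.

Step 6
Reactants: 9 (E)-triarylethylene of unit C
Product: 10 (R)-1-[2-chloro-4-methoxy-6-(triisopropylsilyloxy)phenyl]-1-(3,5-dimethoxyphenyl)-2-[4-(triisopropylsilyloxy)phenyl]ethane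
Conditions: [Ir(cod)((R)-tBu-PHOX)][B(3,5-(CF3)2C6H3)4] (5 mol%), H2 (50 bar), CH2Cl2, 40 °C
Reagents that add atoms: none
Why: asymmetric hydrogenation of an unfunctionalized trisubstituted aryl alkene with a monovalent iridium N,P catalyst; the face is chosen by the position of the single vinylic hydrogen, so the pure E alkene should give the (R) centre by syn addition. Aryl chloride and silyl ethers are inert.

Step 7
Reactants: 10 unit C triarylethane chloride
Product: 11 (R)-2-{2-[1-(3,5-dimethoxyphenyl)-2-(4-triisopropylsilyloxyphenyl)ethyl]-5-methoxy-3-(triisopropylsilyloxy)phenyl}-4,4,5,5-tetramethyl-1,3,2-dioxaborolane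
Conditions: B2pin2, Pd2(dba)3 (2 mol%), XPhos, KOAc, 1,4-dioxane, 100 °C
Reagents that add atoms: bis(pinacolato)diboron, CC1(C)OB(OC1(C)C)B1OC(C)(C)C(C)(C)O1
Why: Miyaura borylation of an aryl chloride; the bulky electron-rich biarylphosphine allows insertion into the ortho-substituted C–Cl bond, and no other halide or triflate is present.

Step 8
Reactants: 11 unit C boronate; 7 (Z)-enol triflate of unit B/C (second portion)
Product: 12 (E)-1-[2-chloro-4-methoxy-6-(triisopropylsilyloxy)phenyl]-1-{2-[(R)-1-(3,5-dimethoxyphenyl)-2-(4-triisopropylsilyloxyphenyl)ethyl]-5-methoxy-3-(triisopropylsilyloxy)phenyl}-2-[4-(triisopropylsilyloxy)phenyl]ethene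
Conditions: PdCl2(dppf) (10 mol%), K3PO4, 1,4-dioxane/H2O (10:1), 90 °C
Reagents that add atoms: none
Why: Suzuki–Miyaura coupling with retention at the enol triflate; PdCl2(dppf) is not expected to activate the electron-rich aryl chloride at this temperature, and wet K3PO4 activates the ortho-branched boronate.

Step 9
Reactants: 12 (E)-triarylethylene of unit B
Product: 13 (S)-1-[2-chloro-4-methoxy-6-(triisopropylsilyloxy)phenyl]-1-{2-[(R)-1-(3,5-dimethoxyphenyl)-2-(4-triisopropylsilyloxyphenyl)ethyl]-5-methoxy-3-(triisopropylsilyloxy)phenyl}-2-[4-(triisopropylsilyloxy)phenyl]ethane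
Conditions: [Ir(cod)((S)-tBu-PHOX)][B(3,5-(CF3)2C6H3)4] (5 mol%), H2 (50 bar), CH2Cl2, 40 °C
Reagents that add atoms: none
Why: same hydrogenation type as step 6 with the antipodal ligand, because the local sense at C3 of unit B is opposite to that of units A and C while the alkene geometry is the same. Catalyst control is expected to override the resident centre three bonds away.

Step 10
Reactants: 13 unit B–C bis(triarylethane) chloride
Product: 14 pinacol boronate of 13 (Bpin in place of Cl; C3 of unit B S, C3 of unit C R)
Conditions: B2pin2, Pd2(dba)3 (2 mol%), XPhos, KOAc, 1,4-dioxane, 100 °C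
Reagents that add atoms: bis(pinacolato)diboron, CC1(C)OB(OC1(C)C)B1OC(C)(C)C(C)(C)O1
Why: Miyaura borylation of the only aryl chloride, as in step 7.

Step 11
Reactants: 5 1-(2-chloro-6-hydroxy-4-methoxyphenyl)-2-(4-hydroxyphenyl)ethan-1-one
Product: 15 1-[2-chloro-4-methoxy-6-(methoxymethoxy)phenyl]-2-[4-(methoxymethoxy)phenyl]ethan-1-one
Conditions: MOMCl (3 equiv), i-Pr2NEt, CH2Cl2, 0 → 40 °C
Reagents that add atoms: chloromethyl methyl ether, COCCl
Why: acetal protection of both phenols; MOM ethers are small, stable to base, palladium and hydrogenation, and come off with acid while the silyl ethers of units B and C stay.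

Step 12
Reactants: 15 bis(MOM) ketone of unit A
Product: 16 (Z)-1-[2-chloro-4-methoxy-6-(methoxymethoxy)phenyl]-2-[4-(methoxymethoxy)phenyl]vinyl trifluoromethanesulfonate
Conditions: KN(SiMe3)2, THF, −78 °C; PhNTf2, −78 → −20 °C
Reagents that add atoms: N-phenylbis(trifluoromethanesulfonimide), O=S(=O)(N(c1ccccc1)S(=O)(=O)C(F)(F)F)C(F)(F)F
Why: enolate O-triflation as in step 4; the same A(1,3) argument should give the Z isomer.

Step 13
Reactants: 14 unit B–C boronate; 16 (Z)-enol triflate of unit A
Product: 17 (E)-triarylethylene of unit A: C4 of the unit B arene of 13 bonded to C1 of a 1-[2-chloro-4-methoxy-6-(methoxymethoxy)phenyl]-2-[4-(methoxymethoxy)phenyl]vinyl group, with the chloroaryl group trans to the 4-(methoxymethoxy)phenyl group (C3 of unit B S, C3 of unit C R)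
Conditions: PdCl2(dppf) (10 mol%), K3PO4, 1,4-dioxane/H2O (10:1), 90 °C
Reagents that add atoms: none
Why: Suzuki–Miyaura coupling with retention, as in step 8; the chloride of 16 is not touched and becomes the ring A handle.

Step 14
Reactants: 17 (E)-triarylethylene of unit A
Product: 18 tris(triarylethane): as 17 with the alkene reduced, new centre C3 of unit A R (unit B S, unit C R)
Conditions: [Ir(cod)((R)-tBu-PHOX)][B(3,5-(CF3)2C6H3)4] (5 mol%), H2 (50 bar), CH2Cl2, 40 °C
Reagents that add atoms: none
Why: same hydrogenation type as step 6 with the (R) ligand; the E geometry should translate into the (R) centre, and MOM and silyl ethers are tolerated by the monovalent iridium catalyst.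

Step 15
Reactants: 18 tris(triarylethane) with MOM groups on unit A
Product: 19 unit A diphenol: as 18 with both methoxymethoxy groups replaced by hydroxyl
Conditions: HCl (3 M aq.), MeOH/THF, 45 °C
Reagents that add atoms: none
Why: acid-catalysed cleavage of aryl MOM acetals; aryl triisopropylsilyl ethers and methyl ethers are stable to dilute HCl, and no acid-labile ring is present yet.

Step 16
Reactants: 19 unit A diphenol
Product: 21 ring A closed: (2R,3R)-4-chloro-2-(4-hydroxyphenyl)-6-methoxy-2,3-dihydrobenzofuran-3-yl group at C4 of the unit B arene (units B and C as in 13), via unit A quinone methide 20 (not isolated)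
Conditions: DDQ (1.05 equiv), CH2Cl2/1,4-dioxane (4:1), 0 °C → rt
Reagents that add atoms: none
Why: DDQ dehydrogenation of the only free 4-hydroxybenzyl group to a para-quinone methide, then 5-exo-trig oxa-1,6-addition of the neighbouring C7a phenol. C2 should form trans to the C3 aryl group, by attack on the open face and by reversibility of the addition.

Step 17
Reactants: 21 ring A phenol
Product: 22 ring A methyl ether: as 21 with the 4-hydroxyphenyl group of ring A as 4-methoxyphenyl
Conditions: MeI, K2CO3, acetone, rt
Reagents that add atoms: iodomethane, CI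
Why: Williamson etherification of the only free phenol; the cap removes the phenol that would let DDQ oxidize C2–H of ring A in step 19.

Step 18
Reactants: 22 ring A methyl ether with four silyl ethers
Product: 23 tetraphenol precursor: (S)-1-[2-hydroxy-4-methoxy-6-(ring A-3-yl)phenyl]-1-{3-hydroxy-5-methoxy-2-[(R)-1-(3,5-dimethoxyphenyl)-2-(4-hydroxyphenyl)ethyl]phenyl}-2-(4-hydroxyphenyl)ethane, ring A being (2R,3R)-4-chloro-6-methoxy-2-(4-methoxyphenyl)-2,3-dihydrobenzofuran
Conditions: Bu4NF (5 equiv), AcOH (5 equiv), THF, 0 °C
Reagents that add atoms: none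
Why: fluoride cleavage of four aryl Si–O bonds; the acetic acid buffer keeps the electron-rich phenols protonated and so limits aerial oxidation.

Step 19
Reactants: 23 tetraphenol precursor
Product: 25 tris(dihydrobenzofuran) chloride: ring A (2R,3R)-4-chloro-6-methoxy-2-(4-methoxyphenyl); ring B (2S,3S)-2-(4-hydroxyphenyl)-6-methoxy, bonded at C4 to C3 of ring A and at C3 to C4 of ring C; ring C (2R,3R)-3-(3,5-dimethoxyphenyl)-2-(4-hydroxyphenyl)-6-methoxy, via bis(quinone methide) 24 (not isolated)
Conditions: DDQ (2.1 equiv, slow addition), CH2Cl2/1,4-dioxane (4:1), 0 °C → rt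
Reagents that add atoms: none
Why: DDQ forms a charge-transfer complex with each free 4-hydroxybenzyl phenol and removes hydride from its CH2 group, which after proton loss gives a para-quinone methide (24 is drawn as the twofold oxidized form; the two events may run one after the other). The closest known reaction type is the DDQ oxidative cyclization of 2'-hydroxyisoflavans to pterocarpans, together with the DDQ dehydrogenation of 4-alkylphenols. Ring B closes when the C7a phenol of unit B adds to the exocyclic methide carbon C2 in a 5-exo-trig oxa-1,6-addition that restores the arene, and ring C closes in the same mode from the C7a phenol of unit C; no other phenol can reach either methide carbon through a small ring. C2 of ring B and C2 of ring C are each controlled by the preset neighbouring C3: the phenol attacks the methide face away from the C3 aryl group, and the addition is reversible through the 4-hydroxyphenyl group, so the trans isomer is also the thermodynamic one. The step needs oxidation at the two CH2 groups only; the three C3–H bonds are benzylic too, but each lies in the plane of its 2,6-disubstituted arene to avoid A(1,3) strain and is not aligned for hydride loss, and C2–H of ring A is protected by the methyl cap. It also needs the new 2-(4-hydroxyphenyl) rings to survive, which the near-stoichiometric oxidant added slowly at 0 °C should secure. Ring closure must outrun tautomerization of the quinone methide to the α-arylstilbene, which would erase C3; the ortho phenol held next to the methide carbon favours closure.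

Step 20
Reactants: 25 tris(dihydrobenzofuran) chloride; 26 3,4-dimethoxystyrene
Product: 27 (E)-stilbene: as 25 with chlorine replaced by an (E)-2-(3,4-dimethoxyphenyl)vinyl group
Conditions: 26 (3 equiv), Pd2(dba)3 (5 mol%), [HP(t-Bu)3]BF4 (12 mol%), Cy2NMe, 1,4-dioxane, 100 °C
Reagents that add atoms: none
Why: Mizoroki–Heck reaction of an aryl chloride; zerovalent palladium with P(t-Bu)3 inserts into the electron-rich C–Cl bond, the styrene inserts with the aryl group on its terminal carbon, and syn β-hydride elimination gives the E alkene. Free phenols are tolerated with the hindered amine base.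

Step 21
Reactants: 27 octamethyl ether
Product: 28 target CNP0099535.1, ring A (2R,3R), ring B (2S,3S), ring C (2R,3R), E alkene
Conditions: BBr3 (20 equiv), CH2Cl2, −78 → 0 °C; MeOH, then H2O
Reagents that add atoms: none
Why: Lewis acid cleavage of all eight aryl methyl ethers by O-complexation and bromide attack on methyl. The two free phenols are borylated at once, which makes their aryl groups poorer donors and disfavours ionization of O1–C2; no stereocentre is touched.

## Compound list

1 | 2-(4-isopropoxyphenyl)acetic acid | CC(C)Oc1ccc(CC(=O)O)cc1 | starting material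
2 | 1-chloro-3,5-dimethoxybenzene | COc1cc(Cl)cc(OC)c1 | starting material
3 | 2-(4-isopropoxyphenyl)acetyl chloride | CC(C)Oc1ccc(CC(=O)Cl)cc1 | intermediate
4 | 1-(2-chloro-4,6-dimethoxyphenyl)-2-(4-isopropoxyphenyl)ethan-1-one | CC(C)Oc1ccc(CC(=O)c2c(Cl)cc(OC)cc2OC)cc1 | intermediate
5 | 1-(2-chloro-6-hydroxy-4-methoxyphenyl)-2-(4-hydroxyphenyl)ethan-1-one | COc1cc(O)c(C(=O)Cc2ccc(O)cc2)c(Cl)c1 | intermediate
6 | bis(triisopropylsilyl) ether of 5 | COc1cc(O[Si](C(C)C)(C(C)C)C(C)C)c(C(=O)Cc2ccc(O[Si](C(C)C)(C(C)C)C(C)C)cc2)c(Cl)c1 | intermediate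
7 | (Z)-enol triflate of 6 | COc1cc(O[Si](C(C)C)(C(C)C)C(C)C)c(/C(OS(=O)(=O)C(F)(F)F)=C/c2ccc(O[Si](C(C)C)(C(C)C)C(C)C)cc2)c(Cl)c1 | intermediate
8 | (3,5-dimethoxyphenyl)boronic acid | COc1cc(OC)cc(B(O)O)c1 | starting material
9 | (E)-triarylethylene of unit C | COc1cc(O[Si](C(C)C)(C(C)C)C(C)C)c(/C(c2cc(OC)cc(OC)c2)=C/c2ccc(O[Si](C(C)C)(C(C)C)C(C)C)cc2)c(Cl)c1 | intermediate
10 | (R)-triarylethane chloride of unit C | COc1cc(O[Si](C(C)C)(C(C)C)C(C)C)c([C@H](Cc2ccc(O[Si](C(C)C)(C(C)C)C(C)C)cc2)c2cc(OC)cc(OC)c2)c(Cl)c1 | intermediate
11 | (R)-triarylethane pinacol boronate of unit C | COc1cc(O[Si](C(C)C)(C(C)C)C(C)C)c([C@H](Cc2ccc(O[Si](C(C)C)(C(C)C)C(C)C)cc2)c2cc(OC)cc(OC)c2)c(B2OC(C)(C)C(C)(C)O2)c1 | intermediate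
12 | (E)-triarylethylene of unit B carrying unit C (R) | COc1cc(O[Si](C(C)C)(C(C)C)C(C)C)c(/C(c2cc(OC)cc(O[Si](C(C)C)(C(C)C)C(C)C)c2[C@H](Cc2ccc(O[Si](C(C)C)(C(C)C)C(C)C)cc2)c2cc(OC)cc(OC)c2)=C/c2ccc(O[Si](C(C)C)(C(C)C)C(C)C)cc2)c(Cl)c1 | intermediate
13 | bis(triarylethane) chloride, unit B (S), unit C (R) | CC(C)[Si](Oc1ccc(C[C@H](c2c(O[Si](C(C)C)(C(C)C)C(C)C)cc(OC)cc2Cl)c2cc(OC)cc(O[Si](C(C)C)(C(C)C)C(C)C)c2[C@H](Cc2ccc(O[Si](C(C)C)(C(C)C)C(C)C)cc2)c2cc(OC)cc(OC)c2)cc1)(C(C)C)C(C)C | intermediate
14 | bis(triarylethane) pinacol boronate, unit B (S), unit C (R) | CC(C)[Si](Oc1ccc(C[C@H](c2c(O[Si](C(C)C)(C(C)C)C(C)C)cc(OC)cc2B2OC(C)(C)C(C)(C)O2)c2cc(OC)cc(O[Si](C(C)C)(C(C)C)C(C)C)c2[C@H](Cc2ccc(O[Si](C(C)C)(C(C)C)C(C)C)cc2)c2cc(OC)cc(OC)c2)cc1)(C(C)C)C(C)C | intermediate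
15 | bis(methoxymethyl) ether of 5 | COCOc1ccc(CC(=O)c2c(Cl)cc(OC)cc2OCOC)cc1 | intermediate
16 | (Z)-enol triflate of 15 | COCOc1ccc(/C=C(/c2c(Cl)cc(OC)cc2OCOC)OS(=O)(=O)C(F)(F)F)cc1 | intermediate
17 | (E)-triarylethylene of unit A carrying units B (S) and C (R) | CC(C)[Si](Oc1ccc(C[C@H](c2c(O[Si](C(C)C)(C(C)C)C(C)C)cc(OC)cc2/C(=C\c2ccc(OCOC)cc2)c2c(Cl)cc(OC)cc2OCOC)c2cc(OC)cc(O[Si](C(C)C)(C(C)C)C(C)C)c2[C@H](Cc2ccc(O[Si](C(C)C)(C(C)C)C(C)C)cc2)c2cc(OC)cc(OC)c2)cc1)(C(C)C)C(C)C | intermediate
18 | tris(triarylethane), unit A (R) with MOM ethers, unit B (S), unit C (R) | CC(C)[Si](Oc1ccc(C[C@H](c2c(O[Si](C(C)C)(C(C)C)C(C)C)cc(OC)cc2[C@@H](Cc2ccc(OCOC)cc2)c2c(Cl)cc(OC)cc2OCOC)c2cc(OC)cc(O[Si](C(C)C)(C(C)C)C(C)C)c2[C@H](Cc2ccc(O[Si](C(C)C)(C(C)C)C(C)C)cc2)c2cc(OC)cc(OC)c2)cc1)(C(C)C)C(C)C | intermediate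
19 | tris(triarylethane) with unit A as diphenol | CC(C)[Si](Oc1ccc(C[C@H](c2c(O[Si](C(C)C)(C(C)C)C(C)C)cc(OC)cc2[C@@H](Cc2ccc(O)cc2)c2c(Cl)cc(OC)cc2O)c2cc(OC)cc(O[Si](C(C)C)(C(C)C)C(C)C)c2[C@H](Cc2ccc(O[Si](C(C)C)(C(C)C)C(C)C)cc2)c2cc(OC)cc(OC)c2)cc1)(C(C)C)C(C)C | intermediate
20 | para-quinone methide of unit A | CC(C)[Si](Oc1ccc(C[C@H](c2c(O[Si](C(C)C)(C(C)C)C(C)C)cc(OC)cc2[C@@H](C=C2C=CC(=O)C=C2)c2c(Cl)cc(OC)cc2O)c2cc(OC)cc(O[Si](C(C)C)(C(C)C)C(C)C)c2[C@H](Cc2ccc(O[Si](C(C)C)(C(C)C)C(C)C)cc2)c2cc(OC)cc(OC)c2)cc1)(C(C)C)C(C)C | intermediate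
21 | ring A (2R,3R) closed with free 4-hydroxyphenyl, units B and C silylated | CC(C)[Si](Oc1ccc(C[C@H](c2c(O[Si](C(C)C)(C(C)C)C(C)C)cc(OC)cc2[C@@H]2c3c(Cl)cc(OC)cc3O[C@H]2c2ccc(O)cc2)c2cc(OC)cc(O[Si](C(C)C)(C(C)C)C(C)C)c2[C@H](Cc2ccc(O[Si](C(C)C)(C(C)C)C(C)C)cc2)c2cc(OC)cc(OC)c2)cc1)(C(C)C)C(C)C | intermediate
22 | ring A (2R,3R) with 4-methoxyphenyl, units B and C silylated | CC(C)[Si](Oc1ccc(C[C@H](c2c(O[Si](C(C)C)(C(C)C)C(C)C)cc(OC)cc2[C@@H]2c3c(Cl)cc(OC)cc3O[C@H]2c2ccc(OC)cc2)c2cc(OC)cc(O[Si](C(C)C)(C(C)C)C(C)C)c2[C@H](Cc2ccc(O[Si](C(C)C)(C(C)C)C(C)C)cc2)c2cc(OC)cc(OC)c2)cc1)(C(C)C)C(C)C | intermediate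
23 | tetraphenolic bis(triarylethane) carrying ring A (chloride) | Oc1ccc(C[C@H](c2c(O)cc(OC)cc2[C@@H]2c3c(Cl)cc(OC)cc3O[C@H]2c2ccc(OC)cc2)c2cc(OC)cc(O)c2[C@H](Cc2ccc(O)cc2)c2cc(OC)cc(OC)c2)cc1 | intermediate
24 | bis(para-quinone methide) of 23 | O=C1C=CC(=C[C@H](c2c(O)cc(OC)cc2[C@@H]2c3c(Cl)cc(OC)cc3O[C@H]2c2ccc(OC)cc2)c2cc(OC)cc(O)c2[C@H](C=C2C=CC(=O)C=C2)c2cc(OC)cc(OC)c2)C=C1 | intermediate
25 | tris(dihydrobenzofuran) with two free 4-hydroxyphenyl groups and the ring A chloride | Oc1ccc([C@H]2Oc3cc(OC)cc([C@@H]4c5c(Cl)cc(OC)cc5O[C@H]4c4ccc(OC)cc4)c3[C@@H]2c2cc(OC)cc3c2[C@@H](c2cc(OC)cc(OC)c2)[C@H](c2ccc(O)cc2)O3)cc1 | intermediate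
26 | 3,4-dimethoxystyrene | C=Cc1ccc(OC)c(OC)c1 | starting material
27 | octamethyl ether of the target | Oc1ccc([C@H]2Oc3cc(OC)cc([C@@H]4c5c(/C=C/c6ccc(OC)c(OC)c6)cc(OC)cc5O[C@H]4c4ccc(OC)cc4)c3[C@@H]2c2cc(OC)cc3c2[C@@H](c2cc(OC)cc(OC)c2)[C@H](c2ccc(O)cc2)O3)cc1 | intermediate
28 | CNP0099535.1 | Oc1ccc([C@H]2Oc3cc(O)cc([C@@H]4c5c(/C=C/c6ccc(O)c(O)c6)cc(O)cc5O[C@H]4c4ccc(O)cc4)c3[C@@H]2c2cc(O)cc3c2[C@@H](c2cc(O)cc(O)c2)[C@H](c2ccc(O)cc2)O3)cc1 | target

## Step count and risk

Total step count: 21. Longest linear sequence: 19 (steps 1–10 and 13–21).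

Step 19 (key step). The most likely failure is over-oxidation: DDQ may remove hydride from C2–H of a newly formed 2-(4-hydroxyphenyl) ring and aromatize it to a benzofuran, because that C–H is activated by both the phenol and O1. The second risk is tautomerization of a quinone methide to the α-arylstilbene before the hindered C7a phenol closes, which would erase C3. The fallback separates oxidation from ring closure. It sets out from 23, which is oxidized with DDQ in CH2Cl2/MeOH at −20 °C so that methanol captures each quinone methide as it forms. This gives the bis(benzylic methyl ether) of the tetraphenol F1 (mixture of epimers at the two methoxy-bearing carbons). After the oxidant is removed, catalytic CF3CO2H in CH2Cl2 at −20 °C re-ionizes both ethers and the C7a phenols close the rings under thermodynamic control. The fallback comes back to the route at 25.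

Step 14 (and, to a lesser degree, steps 9 and 6). The likely failure is low turnover or poor facial selectivity. The alkene carries four ortho substituents on its two geminal arenes, rotation about the C3a–alkene bond may be slow, and the two resident centres can make a mismatched pair with the catalyst. The fallback gives up catalyst control for separation. It sets out from 17, which is reduced with the achiral catalyst [Ir(cod)(PCy3)(py)]PF6 under H2 to give 18 together with its epimer at C3 of unit A F2. The two are diastereomers and are separated by preparative chromatography. The fallback comes back at 18. The same applies to step 9 from 12; step 6 is the least hindered of the three.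

Step 13 (and step 8). The likely failure is slow transmetalation of the ortho-branched boronate, which leaves time for protodeboronation and for hydrolysis of the enol triflate back to the ketone. The fallback changes the nucleophile to zinc. It sets out from 14, which is converted by copper-catalysed iododeboronation (CuI, 1,10-phenanthroline, KI, MeOH/H2O, air) into the aryl iodide F3. Exchange with i-PrMgCl·LiCl at −20 °C and addition of ZnCl2 give the arylzinc chloride F4. Negishi coupling of F4 with 16 under Pd(PPh3)4 in THF at 50 °C comes back to the route at 17.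

Step 20. The likely failure is slow oxidative addition at the ortho-substituted, electron-rich aryl chloride, which leads to catalyst decay and lets the styrene oligomerize; a minor 1,1-diarylethene isomer is also possible. The fallback replaces the Heck reaction by an alkenyl Suzuki–Miyaura coupling. It sets out from 25, which is coupled with (E)-2-(3,4-dimethoxystyryl)-4,4,5,5-tetramethyl-1,3,2-dioxaborolane F5 (from 4-ethynyl-1,2-dimethoxybenzene and pinacolborane) under Pd(OAc)2, SPhos and K3PO4 in 1,4-dioxane/H2O at 80 °C. It comes back at 27.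

Step 21. The likely failure is acid-induced ionization of the O1–C2 bonds followed by epimerization or arene capture, and HBr addition to or oligomerization of the electron-rich stilbene. The fallback takes the stilbene out of the Lewis acid step. It sets out from 25, which is demethylated with BBr3 before the alkene exists, giving the octaphenol chloride F6. Acetylation (Ac2O, pyridine) gives the octaacetate F7. A Heck reaction of F7 with 4-vinyl-1,2-phenylene diacetate F8 under the conditions of step 20 gives the decaacetate F9. Methanolysis with K2CO3 in MeOH comes back to the route at 28.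

## Further compounds

F1 | step 19 | bis(benzylic methyl ether) of tetraphenol 23 | Oc1ccc(C(OC)[C@H](c2c(O)cc(OC)cc2[C@@H]2c3c(Cl)cc(OC)cc3O[C@H]2c2ccc(OC)cc2)c2cc(OC)cc(O)c2[C@H](C(OC)c2ccc(O)cc2)c2cc(OC)cc(OC)c2)cc1
F2 | step 14 | epimer of 18 at C3 of unit A | CC(C)[Si](Oc1ccc(C[C@H](c2c(O[Si](C(C)C)(C(C)C)C(C)C)cc(OC)cc2[C@H](Cc2ccc(OCOC)cc2)c2c(Cl)cc(OC)cc2OCOC)c2cc(OC)cc(O[Si](C(C)C)(C(C)C)C(C)C)c2[C@H](Cc2ccc(O[Si](C(C)C)(C(C)C)C(C)C)cc2)c2cc(OC)cc(OC)c2)cc1)(C(C)C)C(C)C
F3 | step 13 | aryl iodide corresponding to boronate 14 | CC(C)[Si](Oc1ccc(C[C@H](c2c(O[Si](C(C)C)(C(C)C)C(C)C)cc(OC)cc2I)c2cc(OC)cc(O[Si](C(C)C)(C(C)C)C(C)C)c2[C@H](Cc2ccc(O[Si](C(C)C)(C(C)C)C(C)C)cc2)c2cc(OC)cc(OC)c2)cc1)(C(C)C)C(C)C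
F4 | step 13 | arylzinc chloride from F3 | CC(C)[Si](Oc1ccc(C[C@H](c2c(O[Si](C(C)C)(C(C)C)C(C)C)cc(OC)cc2[Zn]Cl)c2cc(OC)cc(O[Si](C(C)C)(C(C)C)C(C)C)c2[C@H](Cc2ccc(O[Si](C(C)C)(C(C)C)C(C)C)cc2)c2cc(OC)cc(OC)c2)cc1)(C(C)C)C(C)C
F5 | step 20 | (E)-2-(3,4-dimethoxystyryl)-4,4,5,5-tetramethyl-1,3,2-dioxaborolane | COc1ccc(/C=C/B2OC(C)(C)C(C)(C)O2)cc1OC
F6 | step 21 | octaphenol chloride from 25 | Oc1ccc([C@H]2Oc3cc(O)cc([C@@H]4c5c(Cl)cc(O)cc5O[C@H]4c4ccc(O)cc4)c3[C@@H]2c2cc(O)cc3c2[C@@H](c2cc(O)cc(O)c2)[C@H](c2ccc(O)cc2)O3)cc1
F7 | step 21 | octaacetate of F6 | CC(=O)Oc1ccc([C@H]2Oc3cc(OC(C)=O)cc([C@@H]4c5c(Cl)cc(OC(C)=O)cc5O[C@H]4c4ccc(OC(C)=O)cc4)c3[C@@H]2c2cc(OC(C)=O)cc3c2[C@@H](c2cc(OC(C)=O)cc(OC(C)=O)c2)[C@H](c2ccc(OC(C)=O)cc2)O3)cc1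
F8 | step 21 | 4-vinyl-1,2-phenylene diacetate | C=Cc1ccc(OC(C)=O)c(OC(C)=O)c1
F9 | step 21 | decaacetate of the target | CC(=O)Oc1ccc([C@H]2Oc3cc(OC(C)=O)cc([C@@H]4c5c(/C=C/c6ccc(OC(C)=O)c(OC(C)=O)c6)cc(OC(C)=O)cc5O[C@H]4c4ccc(OC(C)=O)cc4)c3[C@@H]2c2cc(OC(C)=O)cc3c2[C@@H](c2cc(OC(C)=O)cc(OC(C)=O)c2)[C@H](c2ccc(OC(C)=O)cc2)O3)cc1
A1 | alternative 1 | methyl (2R,3R)-6-methoxy-2-(4-methoxyphenyl)-4-(triflyloxy)-2,3-dihydrobenzofuran-3-carboxylate | O=S(=O)(Oc1cc(OC)cc2c1[C@@H](C(=O)OC)[C@H](c1ccc(OC)cc1)O2)C(F)(F)F
A2 | alternative 1 | (R)-7-methoxy-2-(4-methoxyphenyl)-4-oxochroman-5-yl trifluoromethanesulfonate | O=C1C[C@H](c2ccc(OC)cc2)Oc2cc(OC)cc(OS(=O)(=O)C(F)(F)F)c21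
A3 | alternative 2 | ring B–C unit with C6 ethoxy and C4 diethyl acetal | COc1ccc([C@H]2Oc3cc(OCC)cc(C(OCC)OCC)c3[C@@H]2c2cc(OC)cc3c2[C@@H](c2cc(OC)cc(OC)c2)[C@H](c2ccc(OC)cc2)O3)cc1
A4 | alternative 2 | 1,6-diyne: ethynyl ether on the C2 oxygen and 3,3-diethoxypropynyl group on C3, ring C attached | COc1ccc([C@@H](OC#C)[C@H](C#CC(OCC)OCC)c2cc(OC)cc3c2[C@@H](c2cc(OC)cc(OC)c2)[C@H](c2ccc(OC)cc2)O3)cc1
A5 | alternative 2 | ethoxyacetylene | CCOC#C
A6 | alternative 3 | permethylated tris(dihydrobenzofuran) with bromine at C4 of ring A | COc1ccc([C@H]2Oc3cc(OC)cc([C@@H]4c5c(Br)cc(OC)cc5O[C@H]4c4ccc(OC)cc4)c3[C@@H]2c2cc(OC)cc3c2[C@@H](c2cc(OC)cc(OC)c2)[C@H](c2ccc(OC)cc2)O3)cc1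
A7 | alternative 3 | ring A phenol sulfone: 3-bromo-5-methoxy-2-[(ring B C4-yl)(tosyl)methyl]phenol on the ring B–C unit | COc1ccc([C@H]2Oc3cc(OC)cc(C(c4c(O)cc(OC)cc4Br)S(=O)(=O)c4ccc(C)cc4)c3[C@@H]2c2cc(OC)cc3c2[C@@H](c2cc(OC)cc(OC)c2)[C@H](c2ccc(OC)cc2)O3)cc1
A8 | alternative 3 | (2R,5R)-1-(4-methoxybenzyl)-2,5-dimethylthiolan-1-ium tetrafluoroborate | COc1ccc(C[S+]2[C@H](C)CC[C@H]2C)cc1.F[B-](F)(F)F
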